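(The data are simulated on assumed constants, and the scatter is random.)

At the time of reading, 6.0 h, I set amber and green side by side with the two new flasks, and I looked at no other moment.

| setting | amber | green | theta | gamma |
|---|---|---|---|---|
| electrophile | 0.20 M | 0.20 M | 0.20 M | 0.20 M |
| nucleophile | 0.093 M | 0.20 M | 0.160 M | 0.240 M |
| solid base | 0.060 M | 0.060 M | 0.0600 M | 0.0600 M |
| remark | run made earlier | run made earlier |  |  |
| time |  |  | 6.0 h | 6.0 h |

| run | time / h | electrophile / % | target / % |
|---|---|---|---|
| amber | 0.833 | 93 | 8 |
| amber | 1.50 | 88 | 10 |
| amber | 2.50 | 82 | 13 |
| amber | 3.00 | 85 | 16 |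
| amber | 4.00 | 80 | 18 |
| amber | 5.00 | 77 | 24 |
| amber | 6.00 | 74 | 22 |
| green | 0.833 | 87 | 13 |
| green | 1.50 | 79 | 20 |
| green | 2.50 | 70 | 26 |
| green | 3.00 | 68 | 31 |
| green | 4.00 | 65 | 34 |
| green | 5.00 | 59 | 41 |
| green | 6.00 | 57 | 41 |

(readings scatter by 2 percentage points)

- solid, in amounts per volume of the solution: solid base
- at the start none of the solid base is in solution

1. part of the electrophile that has reacted at the end, theta
2. part of the electrophile that has reacted at the end, gamma
3. what raising the concentration of nucleophile from its lowest to its highest value here does to the part of the electrophile that has reacted (changes below 5 percentage points count as none) (it rises / no change / it falls)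

Amber kept 74% of its electrophile and green 57%. I took a first-order view of the electrophile, with the charged nucleophile standing in for its changing amount, and for each run I divided the natural logarithm of charged over remaining electrophile by the nucleophile charged:

amber: 3.24 M⁻¹

green: 2.81 M⁻¹

I called this number the reach of the nucleophile at that time, and I tried freezing it. With green's reading, the part reacted is one minus the exponential of minus reach times charge:

theta: 36.2%

gamma: 49.1%

The weak link was the freezing, since amber's reach stood above green's, though each rests on one scattered reading. So I let the reach slide in a straight line with the charge: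

theta: reach 2.97 M⁻¹, reacted 37.8%

gamma: reach 2.65 M⁻¹, reacted 47.1%

Those were the numbers I committed to. The forecast interpolated a second-order constant it found “drifting down with conversion, perhaps as the base is used up”. It gave 37% for theta and 47% for gamma, and said it rises.

The simulation gave 37.0% for theta and 46.8% for gamma, so it rises, by 9.8 percentage points.

    solid base ⇌ free base, rate k1*(cs1 - [free base]) while solid is left; crystals form when [free base] > cs1 (solubility = 0.0620 M, k = 1.00 h⁻¹)
    acid set free + free base ⇌ salt of the base, settled at all times (K = 48000 M⁻¹)
    2 nucleophile → homo dimer (k = 0.340 M⁻¹ h⁻¹)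
    electrophile + nucleophile → acid set free + target (k = 0.910 M⁻¹ h⁻¹)
    nucleophile + acid set free ⇌ protonated nucleophile, settled at all times (K = 230 M⁻¹)

Read back, theta's reach was 2.88 M⁻¹ and gamma's 2.63 M⁻¹, the latter below the 2.81 M⁻¹ that green's last reading gave. The neighbour flask is gamma with 0.60 M of nucleophile, other charges and the time held. Gamma's reach frozen there gave 79.4% reacted, but the neighbour flask reached 71.4%, its reach down at 2.09 M⁻¹.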